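Numbering: lactone ring O1–C2(=O)–C3–C4–C5, C6 = exocyclic CH2 on C5, C1'' = first carbon of the E side chain on C3; acyl part C1'(=O)–C2'–C3'(OH)–C4'(=O)–C5'.
Cuts: (a) the ester bond O(on C4)–C1', giving alcohol 12 and acid 24. (b) In 12 the pair C4–OH/C5=C6 is traced back through the 4,5-oxirane 10 to the endocyclic enol lactone 9 (C4=C5, C6 = CH3), and in 9 the ring bond C4–C5 is cut. (c) C4–P and C3=C1'' go back to the Morita–Baylis–Hillman adduct of tetradecanal. (d) In 24 the cuts are C2'–C3' (vinylalane + methacrolein) and C4'=O (from C4'=CH2).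
Enabling feature: C4 (carbinol CH) and C5 (enol-ester carbon) of the butanolide ring are a masked acyloin, two acceptor carbons bridged by O1–C2(=O)–C3. C5/C6 is an acetyl group that can hang on O1 as a mixed anhydride. C4, allylic to C3=C1'', can carry a phosphonium group, become a donor and close the five-membered ring on C5.
Forward order: chain and E alkene (steps 1–3), lactone ring (step 4), temporary oxirane ring on C4/C5 (step 5), its eliminative opening to C4–OH/C5=C6 (step 6). The Z acid is built in parallel (steps 7–11), then come ester union (step 12) and desilylation (step 13).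
Stereochemistry: C4 comes from a catalyst-controlled Shi epoxidation of C4=C5 and C3' from a Sharpless kinetic resolution. The E alkene comes from the SN2' bromination (thermodynamic isomer) and the Z alkene from syn hydroalumination of an ynoate.

Key step: step 4

Assumption: the facial sense of the fructose-derived ketone on 9 is taken to follow that known for 1-substituted cycloalkenes and cyclic enol esters; should it be the opposite, the D-fructose-derived ketone is used in step 5 and nothing else changes.

Step 1
Reactants: 1 tetradecanal; 2 tert-butyl acrylate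
Product: 3 tert-butyl 3-hydroxy-2-methylidenehexadecanoate (racemic)
Conditions: quinuclidine (0.3 equiv), MeOH (1 equiv), neat, rt
Reagents that add atoms: none
Why: Morita–Baylis–Hillman reaction, in which the amine adds to the acrylate, the enolate adds to the aldehyde and the amine is expelled; the carbinol centre forms racemic, which does not matter because step 2 erases it.

Step 2
Reactants: 3 tert-butyl 3-hydroxy-2-methylidenehexadecanoate
Product: 4 (Z)-2-(bromomethyl)hexadec-2-enoic acid
Conditions: 48% aq HBr, conc. H2SO4, CH2Cl2, 0 °C to rt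
Reagents that add atoms: hydrogen bromide, Br
Why: Acid-promoted allylic (SN2') bromination of a Morita–Baylis–Hillman alcohol should give the thermodynamic trisubstituted alkene with the chain trans to the carboxyl group (Z by the CIP rules because CH2Br outranks CO2H), while the same strong acid cleaves the tert-butyl ester by the SN1/E1 path.

Step 3
Reactants: 4 (Z)-2-(bromomethyl)hexadec-2-enoic acid
Product: 5 [(Z)-2-carboxyhexadec-2-en-1-yl]triphenylphosphonium bromide
Conditions: PPh3, MeCN, 60 °C
Reagents that add atoms: triphenylphosphine, c1ccc(cc1)P(c1ccccc1)c1ccccc1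
Why: SN2 quaternisation of PPh3 at the primary allylic bromide (phosphonium salt formation); the free acid is inert and the alkene already has its stable geometry.

Step 4
Reactants: 5 [(Z)-2-carboxyhexadec-2-en-1-yl]triphenylphosphonium bromide; 6 acetic anhydride
Product: 9 (E)-5-methyl-3-tetradecylidenefuran-2(3H)-one, via mixed anhydride salt 7 (not isolated), via allyl ylide 8 (not isolated)
Conditions: Et3N (3 equiv), toluene, rt then reflux
Reagents that add atoms: none
Why: Proposed new method: acetylation of the carboxylate of 5 gives the mixed anhydride 7, Et3N keeps a small stationary concentration of the allyl ylide 8, its carbon C4 adds to the acetyl carbonyl carbon C5, and the betaine closes to an oxaphosphetane that collapses irreversibly to the C4=C5 bond of 9 and Ph3P=O. C4 and C5 are both acceptor carbons in the target (carbinol and enol-ester carbon of a masked acyloin), so the phosphonium group is the helper that reverses the polarity of C4, and it leaves in the same operation. The closest known reaction type is the intramolecular Wittig olefination of ester and mixed-anhydride carbonyl groups under Et3N, which makes benzofurans from 2-(acyloxy)benzylphosphonium salts and isocoumarins from 2-carboxybenzylphosphonium salts and acylating agents; a non-aromatic 2-carboxyallyl salt and a furan-2(3H)-one ring have not been shown. The lactone ring closes 5-exo-trig (C4 onto C5, the carbonyl oxygen staying outside the new ring) across the flat tether C3–C2(=O)–O1, the same ring size and hybridisation pattern as in the benzofuran case. No stereocentre is created, and the C3=C1'' geometry is safe because the isomer set in step 2 is the thermodynamic one even if the delocalised ylide allows rotation. The step needs attack at the acetyl and not the enoyl carbonyl (only the former is within reach of C4 through a five-membered transition state), alpha rather than gamma attack of the allyl ylide, and olefination rather than C-acylation by loss of carboxylate; only the alpha adduct can form the P–O bond, so the reversible side adducts should drain into 9.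

Step 5
Reactants: 9 (E)-5-methyl-3-tetradecylidenefuran-2(3H)-one
Product: 10 (1R,4E,5S)-1-methyl-4-tetradecylidene-2,6-dioxabicyclo[3.1.0]hexan-3-one
Conditions: 1,2:4,5-di-O-isopropylidene-β-L-erythro-2,3-hexodiulo-2,6-pyranose (0.3 equiv), KHSO5 (as 2KHSO5·KHSO4·K2SO4), K2CO3, Bu4NHSO4, MeCN–CH2(OMe)2 / aq Na2B4O7 buffer, 0 °C
Reagents that add atoms: potassium peroxymonosulfate, [K+].[O-]S(=O)(=O)OO
Why: Shi epoxidation (chiral dioxirane, a reaction type established for enol esters): the electrophilic oxidant should take the electron-richer enol-ester bond C4=C5 and not the ester-conjugated C3=C1'', and the spiro transition state with the L-fructose-derived ketone should put the oxygen on the face that makes C4 S (C5 follows in the cis-fused oxirane), the mirror image of the sense known for the D-fructose ketone.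

Step 6
Reactants: 10 (1R,4E,5S)-1-methyl-4-tetradecylidene-2,6-dioxabicyclo[3.1.0]hexan-3-one
Product: 12 (3E,4S)-4-hydroxy-5-methylidene-3-tetradecylideneoxolan-2-one, via trimethylsilyl ether 11 (not isolated)
Conditions: Me3SiOTf, 2,6-lutidine, CH2Cl2, −78 °C; then 0.5 M aq citric acid, THF, 0 °C
Reagents that add atoms: trimethylsilyl trifluoromethanesulfonate, C[Si](C)(C)OS(=O)(=O)C(F)(F)F (its SiMe3 group stays in 11 only)
Why: Proposed new method: O-silylation of the oxirane weakens the C5–O bond (tertiary carbon, cation stabilised by O1) and 2,6-lutidine removes the least hindered adjacent proton, one of the C6 methyl group, which should give the exocyclic enol lactone 11 with the C4–O bond and hence the 4S configuration untouched; the closest known reaction type is the R3SiOTf/amine isomerisation of trisubstituted epoxides to allylic silyl ethers (1-methylcycloalkene oxides give 2-methylidenecycloalkyl silyl ethers), not yet shown on 2-acyloxy epoxides, whose usual acyl shift to an alpha-acyloxy ketone is blocked here because it would need a bridged dioxolanylium ion or a beta-lactone.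

Step 7
Reactants: 13 pentadec-1-yne; 14 di-tert-butyl dicarbonate
Product: 16 tert-butyl hexadec-2-ynoate, via lithium acetylide 15 (not isolated)
Conditions: n-BuLi, THF, −78 °C; then 14, −78 °C to rt; aq NH4Cl
Reagents that add atoms: n-butyllithium, [Li]CCCC (its Li stays in 15 only)
Why: Alkoxycarbonylation of a lithium acetylide with the dicarbonate, a standard route to tert-butyl alk-2-ynoates, with tert-butyl carbonate as the leaving group.

Step 8
Reactants: 16 tert-butyl hexadec-2-ynoate; 17 methacrolein
Product: 19 tert-butyl (Z)-2-(1-hydroxy-2-methylprop-2-en-1-yl)hexadec-2-enoate (racemic), via vinylalane 18 (not isolated)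
Conditions: iBu2AlH, HMPA, THF, 0 °C; then 17, 0 °C; aq potassium sodium tartrate
Reagents that add atoms: diisobutylaluminium hydride, CC(C)C[AlH]CC(C)C (its hydride stays, its Al group stays in 18 only)
Why: Vinylalumination: syn conjugate hydroalumination of the ynoate puts H and Al cis, hence the chain cis to the ester, and the vinylalane should add 1,2 to the aldehyde with retention to give the Z alkene; the carbinol centre is racemic and is resolved in step 9.

Step 9
Reactants: 19 tert-butyl (Z)-2-(1-hydroxy-2-methylprop-2-en-1-yl)hexadec-2-enoate (racemic)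
Product: 20 tert-butyl (2Z)-2-[(1R)-1-hydroxy-2-methylprop-2-en-1-yl]hexadec-2-enoate
Conditions: Ti(OiPr)4, D-(−)-diisopropyl tartrate, tBuOOH (0.6 equiv), 4 Å molecular sieves, CH2Cl2, −20 °C
Reagents that add atoms: none
Why: Sharpless kinetic resolution: with D-(−)-tartrate the titanium catalyst should epoxidise the isopropenyl group of (S)-19 much faster than that of (R)-19 (empirical rule for secondary allylic alcohols, with C2' in the role of the alkyl group), so that 20 is recovered, and the electron-poor enoate alkene does not react.

Step 10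
Reactants: 20 tert-butyl (2Z)-2-[(1R)-1-hydroxy-2-methylprop-2-en-1-yl]hexadec-2-enoate
Product: 22 (2Z)-2-[(1R)-2-methyl-1-(triethylsilyloxy)prop-2-en-1-yl]hexadec-2-enoic acid, via bis(triethylsilyl) compound 21 (not isolated)
Conditions: Et3SiOTf (3 equiv), 2,6-lutidine (4 equiv), CH2Cl2, 0 °C to rt; then pH 7 phosphate buffer, THF, rt
Reagents that add atoms: triethylsilyl trifluoromethanesulfonate, CC[Si](CC)(CC)OS(=O)(=O)C(F)(F)F
Why: Silyl triflate/lutidine silylates the hindered alcohol and converts the tert-butyl ester into the silyl ester with loss of isobutene (known silyl triflate ester cleavage), and only the silyl ester hydrolyses in the neutral buffer; no bond at C3' is touched.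

Step 11
Reactants: 22 (2Z)-2-[(1R)-2-methyl-1-(triethylsilyloxy)prop-2-en-1-yl]hexadec-2-enoic acid
Product: 24 (2Z,3S)-4-oxo-2-tetradecylidene-3-(triethylsilyloxy)pentanoic acid, via ozonide 23 (not isolated)
Conditions: O3/O2, CH2Cl2, −78 °C, stopped at consumption of 22; then Me2S, −78 °C to rt
Reagents that add atoms: ozone, [O-][O+]=O
Why: Ozonolysis with reductive work-up: electrophilic ozone prefers the electron-richer 1,1-disubstituted alkene to the acid-conjugated trisubstituted one, which unmasks the methyl ketone without touching C3' (the descriptor changes from R to S only because C4' now outranks C2').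

Step 12
Reactants: 12 (3E,4S)-4-hydroxy-5-methylidene-3-tetradecylideneoxolan-2-one; 24 (2Z,3S)-4-oxo-2-tetradecylidene-3-(triethylsilyloxy)pentanoic acid
Product: 26 (3S,4E)-2-methylidene-5-oxo-4-tetradecylideneoxolan-3-yl (2Z,3S)-4-oxo-2-tetradecylidene-3-(triethylsilyloxy)pentanoate, via mixed anhydride 25 (not isolated)
Conditions: 2-methyl-6-nitrobenzoic anhydride, Et3N, 4-(dimethylamino)pyridine (0.1 equiv), CH2Cl2, 0 °C to rt
Reagents that add atoms: 2-methyl-6-nitrobenzoic anhydride, Cc1cccc([N+](=O)[O-])c1C(=O)OC(=O)c1c(C)cccc1[N+](=O)[O-] (its aroyl group stays in 25 only)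
Why: Shiina esterification: the pyridine catalyst attacks the enoyl carbonyl of 25 because the 2,6-disubstituted aroyl carbonyl is shielded, and 12 is acylated on oxygen, so that C4 and C3' keep their configuration.

Step 13
Reactants: 26 (3S,4E)-2-methylidene-5-oxo-4-tetradecylideneoxolan-3-yl (2Z,3S)-4-oxo-2-tetradecylidene-3-(triethylsilyloxy)pentanoate
Product: 27 (3S,4E)-2-methylidene-5-oxo-4-tetradecylideneoxolan-3-yl (2Z,3S)-3-hydroxy-4-oxo-2-tetradecylidenepentanoate (target)
Conditions: HF·pyridine, pyridine, THF, 0 °C
Reagents that add atoms: none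
Why: Fluoride-driven cleavage of a secondary triethylsilyl ether under pyridine-buffered, non-basic and non-aqueous conditions, under which the enol lactone, the bis-allylic ester and the alpha-ketol should stay intact.

Compound list
1 | tetradecanal | CCCCCCCCCCCCCC=O | starting material
2 | tert-butyl acrylate | C=CC(=O)OC(C)(C)C | starting material
3 | tert-butyl 3-hydroxy-2-methylidenehexadecanoate (racemic) | C=C(C(=O)OC(C)(C)C)C(O)CCCCCCCCCCCCC | intermediate
4 | (Z)-2-(bromomethyl)hexadec-2-enoic acid | OC(=O)/C(CBr)=C/CCCCCCCCCCCCC | intermediate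
5 | [(Z)-2-carboxyhexadec-2-en-1-yl]triphenylphosphonium bromide | OC(=O)/C(C[P+](c1ccccc1)(c1ccccc1)c1ccccc1)=C/CCCCCCCCCCCCC.[Br-] | intermediate
6 | acetic anhydride | CC(=O)OC(C)=O | starting material
7 | {(Z)-2-[(acetyloxy)carbonyl]hexadec-2-en-1-yl}triphenylphosphonium bromide (mixed anhydride salt) | CC(=O)OC(=O)/C(C[P+](c1ccccc1)(c1ccccc1)c1ccccc1)=C/CCCCCCCCCCCCC.[Br-] | intermediate
8 | acetic (Z)-2-[(triphenyl-λ5-phosphanylidene)methyl]hexadec-2-enoic anhydride (allyl ylide) | CC(=O)OC(=O)/C(C=P(c1ccccc1)(c1ccccc1)c1ccccc1)=C/CCCCCCCCCCCCC | intermediate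
9 | (E)-5-methyl-3-tetradecylidenefuran-2(3H)-one | CC1=C/C(=C\CCCCCCCCCCCCC)C(=O)O1 | intermediate
10 | (1R,4E,5S)-1-methyl-4-tetradecylidene-2,6-dioxabicyclo[3.1.0]hexan-3-one | C[C@@]12OC(=O)/C(=C/CCCCCCCCCCCCC)[C@@H]1O2 | intermediate
11 | (3E,4S)-5-methylidene-3-tetradecylidene-4-(trimethylsilyloxy)oxolan-2-one | C=C1OC(=O)/C(=C/CCCCCCCCCCCCC)[C@@H]1O[Si](C)(C)C | intermediate
12 | (3E,4S)-4-hydroxy-5-methylidene-3-tetradecylideneoxolan-2-one | C=C1OC(=O)/C(=C/CCCCCCCCCCCCC)[C@@H]1O | intermediate
13 | pentadec-1-yne | C#CCCCCCCCCCCCCC | starting material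
14 | di-tert-butyl dicarbonate | CC(C)(C)OC(=O)OC(=O)OC(C)(C)C | starting material
15 | lithium pentadec-1-yn-1-ide | [Li]C#CCCCCCCCCCCCCC | intermediate
16 | tert-butyl hexadec-2-ynoate | CCCCCCCCCCCCCC#CC(=O)OC(C)(C)C | intermediate
17 | methacrolein | C=C(C)C=O | starting material
18 | tert-butyl 2-(diisobutylalumanyl)hexadec-2-enoate, Al cis to the vinyl H, chain cis to the ester | CC(C)(C)OC(=O)/C(=C\CCCCCCCCCCCCC)[Al](CC(C)C)CC(C)C | intermediate
19 | tert-butyl (Z)-2-(1-hydroxy-2-methylprop-2-en-1-yl)hexadec-2-enoate (racemic) | CC(C)(C)OC(=O)/C(=C\CCCCCCCCCCCCC)C(O)C(C)=C | intermediate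
20 | tert-butyl (2Z)-2-[(1R)-1-hydroxy-2-methylprop-2-en-1-yl]hexadec-2-enoate | CC(C)(C)OC(=O)/C(=C\CCCCCCCCCCCCC)[C@H](O)C(C)=C | intermediate
21 | triethylsilyl (2Z)-2-[(1R)-2-methyl-1-(triethylsilyloxy)prop-2-en-1-yl]hexadec-2-enoate | CC[Si](CC)(CC)OC(=O)/C(=C\CCCCCCCCCCCCC)[C@H](O[Si](CC)(CC)CC)C(C)=C | intermediate
22 | (2Z)-2-[(1R)-2-methyl-1-(triethylsilyloxy)prop-2-en-1-yl]hexadec-2-enoic acid | OC(=O)/C(=C\CCCCCCCCCCCCC)[C@H](O[Si](CC)(CC)CC)C(C)=C | intermediate
23 | 1,2,4-trioxolane (ozonide) of 22, mixture at the ring carbon | OC(=O)/C(=C\CCCCCCCCCCCCC)[C@H](O[Si](CC)(CC)CC)C1(C)OCOO1 | intermediate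
24 | (2Z,3S)-4-oxo-2-tetradecylidene-3-(triethylsilyloxy)pentanoic acid | OC(=O)/C(=C\CCCCCCCCCCCCC)[C@H](O[Si](CC)(CC)CC)C(C)=O | intermediate
25 | 2-methyl-6-nitrobenzoic (2Z,3S)-4-oxo-2-tetradecylidene-3-(triethylsilyloxy)pentanoic anhydride | Cc1cccc([N+](=O)[O-])c1C(=O)OC(=O)/C(=C\CCCCCCCCCCCCC)[C@H](O[Si](CC)(CC)CC)C(C)=O | intermediate
26 | (3S,4E)-2-methylidene-5-oxo-4-tetradecylideneoxolan-3-yl (2Z,3S)-4-oxo-2-tetradecylidene-3-(triethylsilyloxy)pentanoate | C=C1OC(=O)/C(=C/CCCCCCCCCCCCC)[C@@H]1OC(=O)/C(=C\CCCCCCCCCCCCC)[C@H](O[Si](CC)(CC)CC)C(C)=O | intermediate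
27 | (3S,4E)-2-methylidene-5-oxo-4-tetradecylideneoxolan-3-yl (2Z,3S)-3-hydroxy-4-oxo-2-tetradecylidenepentanoate | C=C1OC(=O)/C(=C/CCCCCCCCCCCCC)[C@@H]1OC(=O)/C(=C\CCCCCCCCCCCCC)[C@H](O)C(C)=O | target

Total step count: 13. Longest linear sequence: 8 (steps 1–6, 12, 13).

Steps most likely to fail

Step 4. The tetrahedral adduct may lose carboxylate and end as a stabilised C-acyl ylide. The allyl ylide may attack through its gamma carbon, or the exocyclic double bond may drift under Et3N at reflux. The fallback sets out from 1 and comes back at 9. It buys the ring instead of closing it: a Knoevenagel-type condensation of 1 with commercial alpha-angelica lactone (5-methylfuran-2(3H)-one, CC1=CCC(=O)O1), catalytic piperidinium acetate, toluene, azeotropic removal of water. This is the known route to 3-ylidene-5-methylfuran-2(3H)-ones. No compound outside the list is made (F0).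

Step 6. The silylated oxirane may undergo a 1,2-hydride shift from C4 to C5, lose the C4 proton instead of a C6 proton, or open the lactone. The fallback sets out from 9 and comes back at 26, bypassing the oxirane (and step 5) with known reaction types. In a Schenck ene reaction (O2, tetraphenylporphyrin, visible light, CH2Cl2, −20 °C) the only allylic hydrogens are those of the C6 methyl group. Oxygen must therefore end on C4 and the double bond at C5=C6, giving the racemic 4-hydroperoxide F1. PPh3 reduces it to the racemic alcohol F2. Shiina esterification of F2 with the enantiopure acid 24 under the conditions of step 12 gives 26 together with its 4R epimer F3, and the two diastereomers are separated by chromatography.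

Step 12. Reversible conjugate addition of the pyridine catalyst may turn the Z enoyl unit into E. Enolisation of the activated keto acid may epimerise C3' or close it to its own enol lactone, and the enol lactone of 12 may act as a competing acyl donor. The fallback sets out from 9 and comes back at 26. It activates the alcohol instead of the acid under neutral conditions. Step 5 run with the D-fructose-derived ketone gives the enantiomeric oxirane F4. The conditions of step 6 give, through the (R)-silyl ether F5, the (R)-alcohol F6. A Mitsunobu esterification of F6 with 24 (PPh3, diisopropyl azodicarboxylate, toluene, −20 °C) then proceeds with inversion at C4 to 26.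

Further compounds
F0 | step 4 | none | none
F1 | step 6 | (3E)-4-hydroperoxy-5-methylidene-3-tetradecylideneoxolan-2-one (racemic) | C=C1OC(=O)/C(=C/CCCCCCCCCCCCC)C1OO
F2 | step 6 | (3E)-4-hydroxy-5-methylidene-3-tetradecylideneoxolan-2-one (racemic) | C=C1OC(=O)/C(=C/CCCCCCCCCCCCC)C1O
F3 | step 6 | (3R,4E)-2-methylidene-5-oxo-4-tetradecylideneoxolan-3-yl (2Z,3S)-4-oxo-2-tetradecylidene-3-(triethylsilyloxy)pentanoate | C=C1OC(=O)/C(=C/CCCCCCCCCCCCC)[C@H]1OC(=O)/C(=C\CCCCCCCCCCCCC)[C@H](O[Si](CC)(CC)CC)C(C)=O
F4 | step 12 | (1S,4E,5R)-1-methyl-4-tetradecylidene-2,6-dioxabicyclo[3.1.0]hexan-3-one | C[C@]12OC(=O)/C(=C/CCCCCCCCCCCCC)[C@H]1O2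
F5 | step 12 | (3E,4R)-5-methylidene-3-tetradecylidene-4-(trimethylsilyloxy)oxolan-2-one | C=C1OC(=O)/C(=C/CCCCCCCCCCCCC)[C@H]1O[Si](C)(C)C
F6 | step 12 | (3E,4R)-4-hydroxy-5-methylidene-3-tetradecylideneoxolan-2-one | C=C1OC(=O)/C(=C/CCCCCCCCCCCCC)[C@H]1O
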